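**Plan**
1. Labels used here: ten-membered ring C1–C10, with C1/C10 the cis-epoxide carbons (C10 bears CH3), C3 the ketone, C4 the carbon carrying the exocyclic methylene C15, C5 (O-angeloyl), C6 (OH), C7/C8 the lactone-fused carbons; lactone carbons C11 (=C13H2) and C12 (C=O). Target = (1S,5S,6R,7R,8R,10R).
2. Retrosynthesis: C6–C7 is cut last (retro-allylation to a C6 aldehyde and a 3-(bromomethyl)butenolide), then the butenolide C7=C11 bond and the lactone ester (retro-metathesis, retro-esterification), then C3–C4 (retro-Nozaki–Hiyama–Kishi), leaving a C4–C6 vinyl iodide and a C1–C3/C7–C10 epoxy aldehyde.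
3. Forward: the epoxide is made first on the open chain, the fragments are joined at C3–C4, the butenolide is closed by metathesis, and the ten-membered ring is closed last, in the step that delivers the target.
4. Stereochemistry: C5 from (R)-glyceraldehyde acetonide; C8 from (R)-epichlorohydrin; C1/C10 from a Z-alkene (syn-carbomagnesiation) and a ligand-controlled, hydroxyl-directed epoxidation; C6 and C7 in the ring closure under control of C5 and C8.
5. Enabling feature: the α-methylene-γ-butyrolactone ring with the C6 carbinol on its β-carbon C7 (array C6(OH)–C7–C11=C13) is the retron of an allylmetal–aldehyde addition, so a butenolide that already holds the lactone ring can close the carbocycle through C7.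

Key step: step 20

Remark: the chromium coupling that joins the two fragments should give both C3 epimers; C3 is written without a stereodescriptor in the open-chain compounds until it becomes the ketone carbon.

**Step 1**
Reactants: 1 (R)-2,2-dimethyl-1,3-dioxolane-4-carbaldehyde
Product: 2 (S)-4-ethynyl-2,2-dimethyl-1,3-dioxolane
Conditions: dimethyl (1-diazo-2-oxopropyl)phosphonate, K2CO3, MeOH, 0 °C to rt
Reagents that add atoms: dimethyl (1-diazo-2-oxopropyl)phosphonate CC(=O)C(=[N+]=[N-])P(=O)(OC)OC
Why: Seyferth–Gilbert homologation with the Ohira–Bestmann reagent converts the aldehyde into the terminal alkyne under carbonate conditions mild enough to leave the α-alkoxy stereocentre (future C5) untouched.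

**Step 2**
Reactants: 2 (S)-4-ethynyl-2,2-dimethyl-1,3-dioxolane
Product: 4 (R)-4-(1-iodoethenyl)-2,2-dimethyl-1,3-dioxolane, via α-stannylalkene 3 (not isolated)
Conditions: Bu3SnH, Mo(CO)3(CNtBu)3 (cat.), hydroquinone, THF, 55 °C; then I2, CH2Cl2, 0 °C
Reagents that add atoms: tributyltin hydride CCCC[SnH](CCCC)CCCC (its tin stays only in 3); iodine II
Why: Molybdenum-catalysed hydrostannation of propargylic ethers places tin on the internal alkyne carbon next to the oxygenated centre, and iododestannylation then gives the 2-iodo-1-alkene, so C4 carries the halide and C15 is the CH2.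

**Step 3**
Reactants: 4 (R)-4-(1-iodoethenyl)-2,2-dimethyl-1,3-dioxolane
Product: 5 (R)-3-iodobut-3-ene-1,2-diol
Conditions: AcOH/H2O 4:1, 40 °C
Reagents that add atoms: none
Why: Acid hydrolysis of the acetonide frees the diol without involving the stereocentre or the vinyl iodide.

**Step 4**
Reactants: 5 (R)-3-iodobut-3-ene-1,2-diol
Product: 6 (R)-1-[(tert-butyldimethylsilyl)oxy]-3-iodobut-3-en-2-ol
Conditions: TBSCl (1 equiv), imidazole, CH2Cl2, −20 to 0 °C
Reagents that add atoms: tert-butyldimethylsilyl chloride CC(C)(C)[Si](C)(C)Cl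
Why: The primary hydroxyl (future C6 oxygen) is silylated selectively over the hindered secondary allylic one for steric reasons.

**Step 5**
Reactants: 6 (R)-1-[(tert-butyldimethylsilyl)oxy]-3-iodobut-3-en-2-ol
Product: 7 (R)-1-[(tert-butyldimethylsilyl)oxy]-3-iodobut-3-en-2-yl (Z)-2-methylbut-2-enoate
Conditions: angelic acid, 2,4,6-trichlorobenzoyl chloride, Et3N, toluene, rt; then 6, toluene, 80 °C
Reagents that add atoms: angelic acid C/C=C(/C)C(=O)O
Why: Yamaguchi esterification through the mixed anhydride, run without a nucleophilic amine catalyst, acylates the secondary alcohol while suppressing Z-to-E isomerisation of the angelate.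

**Step 6**
Reactants: 8 tert-butyl(but-3-yn-1-yloxy)dimethylsilane; 9 (R)-epichlorohydrin
Product: 10 (R)-8-[(tert-butyldimethylsilyl)oxy]-1-chlorooct-4-yn-2-ol
Conditions: 8, n-BuLi, THF, −78 °C; BF3·OEt2; then 9, −78 °C
Reagents that add atoms: none
Why: BF3-promoted alkynylation of the terminal epoxide takes place at the unsubstituted carbon, so the C–O bond of the stereocentre is not touched and (R)-9 gives the (R)-chlorohydrin (future C8).

**Step 7**
Reactants: 10 (R)-8-[(tert-butyldimethylsilyl)oxy]-1-chlorooct-4-yn-2-ol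
Product: 12 (R)-8-[(tert-butyldimethylsilyl)oxy]oct-1-en-5-yn-3-ol, via terminal epoxide 11 (not isolated)
Conditions: Me3S+ I−, n-BuLi (excess ylide), THF, −10 °C to rt
Reagents that add atoms: trimethylsulfonium iodide C[S+](C)C.[I-]
Why: Dimethylsulfonium methylide first closes the chlorohydrin to the epoxide and then opens it at CH2 and eliminates dimethyl sulfide (one-carbon homologation of an epoxide to an allylic alcohol), which gives the vinyl carbinol with C8 unchanged.

**Step 8**
Reactants: 12 (R)-8-[(tert-butyldimethylsilyl)oxy]oct-1-en-5-yn-3-ol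
Product: 13 (R)-tert-butyl({6-[(4-methoxybenzyl)oxy]oct-7-en-3-yn-1-yl}oxy)dimethylsilane
Conditions: NaH, 4-methoxybenzyl chloride, Bu4NI (cat.), THF/DMF, 0 °C to rt
Reagents that add atoms: 4-methoxybenzyl chloride COc1ccc(CCl)cc1
Why: Williamson etherification masks the C8 hydroxyl so that only the C3 hydroxyl can direct the later carbometalation and epoxidation.

**Step 9**
Reactants: 13 (R)-tert-butyl({6-[(4-methoxybenzyl)oxy]oct-7-en-3-yn-1-yl}oxy)dimethylsilane
Product: 14 (R)-6-[(4-methoxybenzyl)oxy]oct-7-en-3-yn-1-ol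
Conditions: TBAF, THF, 0 °C
Reagents that add atoms: none
Why: Fluoride cleaves the primary silyl ether and leaves the PMB ether, alkyne and vinyl group alone.

**Step 10**
Reactants: 14 (R)-6-[(4-methoxybenzyl)oxy]oct-7-en-3-yn-1-ol
Product: 16 (3Z,6R)-6-[(4-methoxybenzyl)oxy]-4-methylocta-3,7-dien-1-ol, via alkenylmagnesium alkoxide 15 (not isolated)
Conditions: MeMgBr (excess), Fe(acac)3 (cat.), THF, −78 to 0 °C; then aq NH4Cl
Reagents that add atoms: methylmagnesium bromide C[Mg]Br
Why: Iron-catalysed, alkoxide-directed syn-carbomagnesiation of the homopropargylic alcohol delivers methyl to the distal alkyne carbon (C10) and magnesium to the proximal one (C1), so protonation gives the Z-trisubstituted alkene with C2 and C9 cis.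

**Step 11**
Reactants: 16 (3Z,6R)-6-[(4-methoxybenzyl)oxy]-4-methylocta-3,7-dien-1-ol
Product: 17 2-[(2S,3R)-3-{(2R)-2-[(4-methoxybenzyl)oxy]but-3-en-1-yl}-3-methyloxiran-2-yl]ethan-1-ol
Conditions: VO(OiPr)3 (cat.), C2-symmetric cyclohexane-1,2-diamine-derived bis-hydroxamic acid ligand (cat., antipode that gives the C1 S, C10 R epoxide), cumene hydroperoxide, toluene, 0 °C to rt
Reagents that add atoms: cumene hydroperoxide CC(C)(OO)c1ccccc1
Why: Vanadium/bis-hydroxamic acid catalysed asymmetric epoxidation of homoallylic alcohols is directed by the C3 hydroxyl and is stereospecific, so the Z-alkene gives the cis-epoxide, the ligand sets C1 and C10, and the undirected vinyl group does not react.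

**Step 12**
Reactants: 17 2-[(2S,3R)-3-{(2R)-2-[(4-methoxybenzyl)oxy]but-3-en-1-yl}-3-methyloxiran-2-yl]ethan-1-ol
Product: 18 2-[(2S,3R)-3-{(2R)-2-[(4-methoxybenzyl)oxy]but-3-en-1-yl}-3-methyloxiran-2-yl]acetaldehyde
Conditions: Dess–Martin periodinane, NaHCO3, CH2Cl2, 0 °C; used crude at once
Reagents that add atoms: none
Why: Buffered Dess–Martin oxidation gives the β,γ-epoxy aldehyde under non-basic conditions that should avoid β-elimination of the epoxide.

**Step 13**
Reactants: 18 2-[(2S,3R)-3-{(2R)-2-[(4-methoxybenzyl)oxy]but-3-en-1-yl}-3-methyloxiran-2-yl]acetaldehyde; 7 (R)-1-[(tert-butyldimethylsilyl)oxy]-3-iodobut-3-en-2-yl (Z)-2-methylbut-2-enoate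
Product: 20 open-chain C3 carbinol (1S,5S,8R,10R; both C3 epimers; C5 O-angeloyl; C6 OTBS; C8 OPMB; vinyl on C8), via alkenylchromium species 19 (not isolated)
Conditions: CrCl2 (excess), NiCl2 (cat.), DMSO, rt
Reagents that add atoms: none
Why: The Nozaki–Hiyama–Kishi coupling turns the vinyl iodide into an alkenylchromium species that adds only to the aldehyde under neutral conditions, which forms C3–C4 in the presence of the epoxide, both esters and the silyl ether, and the C3 epimer mixture is harmless because C3 later becomes the ketone.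

**Step 14**
Reactants: 20 open-chain C3 carbinol
Product: 21 open-chain bis-silyl ether (1S,5S,8R,10R; C3 OTBS; C6 OTBS; C8 OPMB)
Conditions: TBSCl, imidazole, DMAP (cat.), DMF, rt
Reagents that add atoms: tert-butyldimethylsilyl chloride CC(C)(C)[Si](C)(C)Cl
Why: Silylation under mildly basic conditions masks C3 as a carbinol ether, so that the lactone ester can be placed on C8 alone and the labile α-methylene-β-acyloxy ketone appears only just before ring closure.

**Step 15**
Reactants: 21 open-chain bis-silyl ether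
Product: 22 open-chain C8 allylic alcohol (1S,5S,8R,10R; C3 OTBS; C6 OTBS)
Conditions: DDQ, CH2Cl2/pH 7 buffer, 0 °C
Reagents that add atoms: none
Why: Oxidative cleavage of the PMB ether under buffered neutral conditions frees the C8 hydroxyl without touching the epoxide, silyl ethers or angelate.

**Step 16**
Reactants: 22 open-chain C8 allylic alcohol
Product: 23 C8 2-(bromomethyl)acrylate (1S,5S,8R,10R; C3 OTBS; C6 OTBS)
Conditions: 2-(bromomethyl)acrylic acid, DIC, DMAP (cat.), CH2Cl2, −20 to 0 °C
Reagents that add atoms: 2-(bromomethyl)acrylic acid C=C(CBr)C(=O)O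
Why: Carbodiimide esterification installs all four lactone carbons (C11, C12, C13 and the methylene lost later) on the C8 oxygen with retention at C8.

**Step 17**
Reactants: 23 C8 2-(bromomethyl)acrylate
Product: 24 (5R)-3-(bromomethyl)furan-2(5H)-one carrying at its C5 (= C8) the chain C9H2–[C10(CH3)–O–C1H cis-epoxide]–C2H2–C3H(OTBS)–C4(=CH2)–C5H(O-angeloyl)–C6H2OTBS
Conditions: second-generation Hoveyda–Grubbs catalyst RuCl2(=CH-C6H4-2-OiPr)(H2IMes) (cat.), toluene, 60 °C
Reagents that add atoms: none
Why: Ring-closing metathesis between the C8 vinyl group and the acrylate gives the five-membered butenolide, the only small ring available, because the hindered 1,1-disubstituted C4=C15 alkene and the angelate are poor metathesis partners and a phosphine-free catalyst tolerates the allylic bromide.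

**Step 18**
Reactants: 24 bis-silyl bromomethyl butenolide
Product: 25 bromomethyl butenolide diol (1S,5S,8R,10R; C3 OH; C6 OH)
Conditions: HF·pyridine, THF, 0 °C to rt
Reagents that add atoms: none
Why: Acidic fluoride removes both silyl ethers under conditions known to spare trisubstituted epoxides, and it avoids the basic fluoride that would attack the allylic bromide or move the angelate.

**Step 19**
Reactants: 25 bromomethyl butenolide diol
Product: 26 keto aldehyde (1S,5S,8R,10R): (5R)-3-(bromomethyl)butenolide with C3 ketone, C4 methylene, C5 O-angeloyl and C6 aldehyde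
Conditions: Dess–Martin periodinane (excess), NaHCO3, CH2Cl2, 0 °C to rt; used at once
Reagents that add atoms: none
Why: One buffered Dess–Martin oxidation converts the allylic C3 carbinol into the enone and the primary C6 alcohol into the aldehyde, removing the undefined C3 centre and revealing both carbonyl groups only at the last moment.

**Step 20**
Reactants: 26 keto aldehyde
Product: 28 target CNP0348992.4 (1S,5S,6R,7R,8R,10R), via allylchromium species 27 (not isolated)
Conditions: CrCl2 (excess), THF, rt; 26 added slowly by syringe pump to about 2 mM; aqueous work-up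
Reagents that add atoms: none
Why: Two CrCl2 reduce the allylic C13–Br bond of 26 to the trivalent allylchromium species 27, whose γ-carbon C7 adds to the C6 aldehyde through a six-membered chair-like Zimmerman–Traxler transition state with allylic transposition, so one C–C bond (C6–C7) closes the ten-membered carbocycle and moves the double bond into the exocyclic C11=C13 position of the lactone. The closest known reaction type is the chromium-mediated Nozaki–Hiyama (Barbier-type) allylation of aldehydes with 2-(bromomethyl)-2-alkenoates and 3-(bromomethyl)butenolides, used between molecules to make β-(hydroxyalkyl)-α-methylene-γ-lactones and within one molecule to close medium rings. The ring closes in a 10-exo-trig mode at the aldehyde carbon, on a chain pre-bent by the cis-epoxide and by the sp2 carbons C3, C4, C11 and C12. C7 is set by attack on the butenolide face anti to the C9 substituent at C8, which gives the trans ring fusion (7R). C6 is set by the chair transition state with the ring-locked allyl geometry (C8 trans to C13), which places the new hydroxyl anti to C8, and by Felkin–Anh approach anti to the C5 angeloyloxy group, which places it anti to O5 (6R), so all three elements point to the same diastereomer. The step needs aldehyde-over-ketone chemoselectivity (the cis-epoxide would permit a seven-membered closure onto C3) and ring closure over oligomerisation: the ester-stabilised allylchromium is a weak nucleophile that adds to aldehydes far faster than to a cross-conjugated α-branched ketone and does not add in a conjugate sense, and slow addition into excess CrCl2 keeps 27 at millimolar concentration.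

**Compound list**
1 | (R)-2,2-dimethyl-1,3-dioxolane-4-carbaldehyde ((R)-glyceraldehyde acetonide) | O=C[C@@H]1OC(C)(C)OC1 | starting material
2 | (S)-4-ethynyl-2,2-dimethyl-1,3-dioxolane | C#C[C@@H]1OC(C)(C)OC1 | intermediate
3 | tributyl{1-[(4R)-2,2-dimethyl-1,3-dioxolan-4-yl]ethenyl}stannane (not isolated) | C=C([Sn](CCCC)(CCCC)CCCC)[C@@H]1OC(C)(C)OC1 | intermediate
4 | (R)-4-(1-iodoethenyl)-2,2-dimethyl-1,3-dioxolane | C=C(I)[C@@H]1OC(C)(C)OC1 | intermediate
5 | (R)-3-iodobut-3-ene-1,2-diol | C=C(I)[C@H](O)CO | intermediate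
6 | (R)-1-[(tert-butyldimethylsilyl)oxy]-3-iodobut-3-en-2-ol | C=C(I)[C@H](O)CO[Si](C)(C)C(C)(C)C | intermediate
7 | (R)-1-[(tert-butyldimethylsilyl)oxy]-3-iodobut-3-en-2-yl (Z)-2-methylbut-2-enoate (C4–C6 fragment, C15 = CH2) | C=C(I)[C@H](OC(=O)/C(C)=C\C)CO[Si](C)(C)C(C)(C)C | intermediate
8 | tert-butyl(but-3-yn-1-yloxy)dimethylsilane | C#CCCO[Si](C)(C)C(C)(C)C | starting material
9 | (R)-epichlorohydrin | ClC[C@H]1CO1 | starting material
10 | (R)-8-[(tert-butyldimethylsilyl)oxy]-1-chlorooct-4-yn-2-ol | ClC[C@H](O)CC#CCCO[Si](C)(C)C(C)(C)C | intermediate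
11 | (R)-tert-butyldimethyl{[5-(oxiran-2-yl)pent-3-yn-1-yl]oxy}silane (not isolated) | C1[C@H](O1)CC#CCCO[Si](C)(C)C(C)(C)C | intermediate
12 | (R)-8-[(tert-butyldimethylsilyl)oxy]oct-1-en-5-yn-3-ol | C=C[C@H](O)CC#CCCO[Si](C)(C)C(C)(C)C | intermediate
13 | (R)-tert-butyl({6-[(4-methoxybenzyl)oxy]oct-7-en-3-yn-1-yl}oxy)dimethylsilane | C=C[C@H](OCc1ccc(OC)cc1)CC#CCCO[Si](C)(C)C(C)(C)C | intermediate
14 | (R)-6-[(4-methoxybenzyl)oxy]oct-7-en-3-yn-1-ol | C=C[C@H](OCc1ccc(OC)cc1)CC#CCCO | intermediate
15 | bromomagnesium alkoxide of the C1-bromomagnesio alkene (methyl and magnesium cis on C10=C1; not isolated) | C=C[C@H](OCc1ccc(OC)cc1)C/C(C)=C(/[Mg]Br)CCO[Mg]Br | intermediate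
16 | (3Z,6R)-6-[(4-methoxybenzyl)oxy]-4-methylocta-3,7-dien-1-ol | C=C[C@H](OCc1ccc(OC)cc1)C/C(C)=C\CCO | intermediate
17 | 2-[(2S,3R)-3-{(2R)-2-[(4-methoxybenzyl)oxy]but-3-en-1-yl}-3-methyloxiran-2-yl]ethan-1-ol | C=C[C@H](OCc1ccc(OC)cc1)C[C@@]1(C)O[C@H]1CCO | intermediate
18 | 2-[(2S,3R)-3-{(2R)-2-[(4-methoxybenzyl)oxy]but-3-en-1-yl}-3-methyloxiran-2-yl]acetaldehyde | C=C[C@H](OCc1ccc(OC)cc1)C[C@@]1(C)O[C@H]1CC=O | intermediate
19 | (R)-alkenylchromium dichloride from 7 (trivalent chromium on C4; not isolated) | C=C([Cr](Cl)Cl)[C@H](OC(=O)/C(C)=C\C)CO[Si](C)(C)C(C)(C)C | intermediate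
20 | open-chain C3 carbinol, (1S,5S,8R,10R), both C3 epimers: C8(vinyl)(OPMB)–C9H2–cis-epoxide C10(CH3)/C1–C2H2–C3H(OH)–C4(=CH2)–C5H(O-angeloyl)–C6H2OTBS | C=C[C@H](OCc1ccc(OC)cc1)C[C@@]1(C)O[C@H]1CC(O)C(=C)[C@H](OC(=O)/C(C)=C\C)CO[Si](C)(C)C(C)(C)C | intermediate
21 | C3 O-TBS ether of 20 | C=C[C@H](OCc1ccc(OC)cc1)C[C@@]1(C)O[C@H]1CC(O[Si](C)(C)C(C)(C)C)C(=C)[C@H](OC(=O)/C(C)=C\C)CO[Si](C)(C)C(C)(C)C | intermediate
22 | C8 alcohol from 21 (PMB removed) | C=C[C@H](O)C[C@@]1(C)O[C@H]1CC(O[Si](C)(C)C(C)(C)C)C(=C)[C@H](OC(=O)/C(C)=C\C)CO[Si](C)(C)C(C)(C)C | intermediate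
23 | C8 2-(bromomethyl)prop-2-enoate of 22 | C=C[C@H](OC(=O)C(=C)CBr)C[C@@]1(C)O[C@H]1CC(O[Si](C)(C)C(C)(C)C)C(=C)[C@H](OC(=O)/C(C)=C\C)CO[Si](C)(C)C(C)(C)C | intermediate
24 | (5R)-3-(bromomethyl)furan-2(5H)-one with the C9–C6 chain (C3 OTBS, C6 OTBS; 1S,5S,8R,10R) | BrCC1=C[C@@H](C[C@@]2(C)O[C@H]2CC(O[Si](C)(C)C(C)(C)C)C(=C)[C@H](OC(=O)/C(C)=C\C)CO[Si](C)(C)C(C)(C)C)OC1=O | intermediate
25 | diol from 24 (C3 OH, C6 OH) | BrCC1=C[C@@H](C[C@@]2(C)O[C@H]2CC(O)C(=C)[C@H](OC(=O)/C(C)=C\C)CO)OC1=O | intermediate
26 | keto aldehyde (C3 ketone, C6 aldehyde; 1S,5S,8R,10R) | BrCC1=C[C@@H](C[C@@]2(C)O[C@H]2CC(=O)C(=C)[C@H](OC(=O)/C(C)=C\C)C=O)OC1=O | intermediate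
27 | allylchromium dichloride from 26 (trivalent chromium on C13; not isolated) | Cl[Cr](Cl)CC1=C[C@@H](C[C@@]2(C)O[C@H]2CC(=O)C(=C)[C@H](OC(=O)/C(C)=C\C)C=O)OC1=O | intermediate
28 | CNP0348992.4, (1S,5S,6R,7R,8R,10R)-1,10-epoxy-6-hydroxy-5-[(Z)-2-methylbut-2-enoyloxy]-3-oxogermacra-4(15),11(13)-dien-12,8-olide in the labels used here | C=C1C(=O)O[C@@H]2C[C@@]3(C)O[C@H]3CC(=O)C(=C)[C@H](OC(=O)/C(C)=C\C)[C@H](O)[C@@H]12 | target

**Count**
Total steps: 20. Longest linear sequence: 15 steps (steps 6–20, from 8 and 9); the branch to 7 is 5 steps (steps 1–5).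

**Steps most likely to fail**

Step 20 (ring closure). What may go wrong: chain-to-chain allylation may outrun the ten-membered closure, the allylchromium may add to the C3 ketone in the seven-membered mode, or the strained macrocyclic transition state may lose facial control at C6. The fallback reverses the order of the two chromium couplings, so that C6–C7 is made between fragments and the ring is closed at C3–C4 by an intramolecular Nozaki–Hiyama–Kishi reaction; it sets out from 17 and 7. Silylation of 17 (TBSCl, imidazole) gives the C3 silyl ether F1, DDQ gives the C8 alcohol F2, esterification with 2-(bromomethyl)acrylic acid (DIC, DMAP cat.) gives the acrylate F3, and ring-closing metathesis with the second-generation Hoveyda–Grubbs catalyst gives the bromomethyl butenolide F4. In parallel, 7 is desilylated with HF·pyridine to the primary alcohol F5 and oxidised with Dess–Martin periodinane to the α-angeloyloxy aldehyde F6. CrCl2 in THF then joins F4 and F6 in an intermolecular Barbier allylation, a reaction with direct precedent for 5-substituted 3-(bromomethyl)butenolides, to give the α-methylene lactone F7 with the C6/C7 sense argued for step 20. HF·pyridine frees the C3 hydroxyl to give the diol F8, TEMPO/PhI(OAc)2 oxidises only the primary hydroxyl to the aldehyde F9, and CrCl2 with NiCl2 (cat.) in DMSO at high dilution closes the ring to the macrocyclic C3 alcohol F10 (either C3 epimer). MnO2 in CH2Cl2 oxidises the allylic C3 hydroxyl alone, and the sequence comes back to the route at 28.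

Step 13 (fragment union). What may go wrong: the β,γ-epoxy aldehyde may enolise and open its epoxide (β-elimination) before it is captured, and the 2-chromioallyl ester may expel angelate to give an allene. The fallback joins the fragments before the epoxide exists and makes the epoxide afterwards under reagent control; it sets out from 16 and 7. Dess–Martin oxidation of 16 gives the Z-β,γ-unsaturated aldehyde F11, which is used at once. CrCl2/NiCl2 (cat.) coupling with 7 gives the C3 carbinol F12, and TBSCl/imidazole gives the bis-silyl ether F13. Shi epoxidation with the L-fructose-derived ketone (KHSO5 as Oxone, K2CO3 buffer, MeCN/dimethoxymethane, 0 °C) then oxidises only the electron-rich trisubstituted alkene. The enantiomer of the ketone is chosen from the spiro transition-state model for the C1 S, C10 R epoxide, and the sequence comes back to the route at 21.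

Step 19 (double oxidation). What may go wrong: the diol and the keto aldehyde may degrade during handling, through 5-endo opening of the epoxide by the free C3 hydroxyl, angeloyl migration from O5 to O6, loss of angelate from the α-methylene-β-acyloxy ketone, or epimerisation at C5 of the α-acyloxy aldehyde. The fallback keeps C3 masked through the ring closure and makes the ketone last; it sets out from 24. Short treatment with HF·pyridine buffered with pyridine at 0 °C cleaves only the primary silyl ether to give the C6 alcohol F14, and Dess–Martin oxidation gives the aldehyde F15. CrCl2 in THF at high dilution closes the ring, with no competing ketone, to the macrocyclic silyl ether F16. HF·pyridine then gives the macrocyclic C3 alcohol F10, and MnO2 oxidises it to rejoin the route at 28.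

**Further compounds**
F1 | step 20 | C3 O-TBS ether of 17 | C=C[C@H](OCc1ccc(OC)cc1)C[C@@]1(C)O[C@H]1CCO[Si](C)(C)C(C)(C)C
F2 | step 20 | C8 alcohol from F1 (PMB removed) | C=C[C@H](O)C[C@@]1(C)O[C@H]1CCO[Si](C)(C)C(C)(C)C
F3 | step 20 | C8 2-(bromomethyl)prop-2-enoate of F2 | C=C[C@H](OC(=O)C(=C)CBr)C[C@@]1(C)O[C@H]1CCO[Si](C)(C)C(C)(C)C
F4 | step 20 | (5R)-3-(bromomethyl)furan-2(5H)-one with the C9–C3 epoxy chain ending in C3 OTBS | BrCC1=C[C@@H](C[C@@]2(C)O[C@H]2CCO[Si](C)(C)C(C)(C)C)OC1=O
F5 | step 20 | (R)-1-hydroxy-3-iodobut-3-en-2-yl (Z)-2-methylbut-2-enoate | C=C(I)[C@H](OC(=O)/C(C)=C\C)CO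
F6 | step 20 | (R)-3-iodo-1-oxobut-3-en-2-yl (Z)-2-methylbut-2-enoate | C=C(I)[C@H](OC(=O)/C(C)=C\C)C=O
F7 | step 20 | α-methylene-γ-lactone Barbier adduct (C6 OH, C5 O-angeloyl, C4 vinyl iodide, C3 OTBS; C1, C5–C8 and C10 as in 28) | C=C1C(=O)O[C@H](C[C@@]2(C)O[C@H]2CCO[Si](C)(C)C(C)(C)C)[C@H]1[C@@H](O)[C@@H](OC(=O)/C(C)=C\C)C(I)=C
F8 | step 20 | diol from F7 (C3 OH primary, C6 OH) | C=C1C(=O)O[C@H](C[C@@]2(C)O[C@H]2CCO)[C@H]1[C@@H](O)[C@@H](OC(=O)/C(C)=C\C)C(I)=C
F9 | step 20 | C3 aldehyde from F8 | C=C1C(=O)O[C@H](C[C@@]2(C)O[C@H]2CC=O)[C@H]1[C@@H](O)[C@@H](OC(=O)/C(C)=C\C)C(I)=C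
F10 | step 20 | macrocyclic C3 alcohol (3-hydroxy analogue of 28, either C3 epimer) | C=C1C(=O)O[C@@H]2C[C@@]3(C)O[C@H]3CC(O)C(=C)[C@H](OC(=O)/C(C)=C\C)[C@H](O)[C@@H]12
F11 | step 13 | (3Z,6R)-6-[(4-methoxybenzyl)oxy]-4-methylocta-3,7-dienal | C=C[C@H](OCc1ccc(OC)cc1)C/C(C)=C\CC=O
F12 | step 13 | alkene analogue of 20 (Z-C1=C10 in place of the epoxide; both C3 epimers) | C=C[C@H](OCc1ccc(OC)cc1)C/C(C)=C\CC(O)C(=C)[C@H](OC(=O)/C(C)=C\C)CO[Si](C)(C)C(C)(C)C
F13 | step 13 | alkene analogue of 21 (C3 OTBS) | C=C[C@H](OCc1ccc(OC)cc1)C/C(C)=C\CC(O[Si](C)(C)C(C)(C)C)C(=C)[C@H](OC(=O)/C(C)=C\C)CO[Si](C)(C)C(C)(C)C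
F14 | step 19 | C6 alcohol from 24 with C3 OTBS kept | BrCC1=C[C@@H](C[C@@]2(C)O[C@H]2CC(O[Si](C)(C)C(C)(C)C)C(=C)[C@H](OC(=O)/C(C)=C\C)CO)OC1=O
F15 | step 19 | C6 aldehyde from F14 with C3 OTBS | BrCC1=C[C@@H](C[C@@]2(C)O[C@H]2CC(O[Si](C)(C)C(C)(C)C)C(=C)[C@H](OC(=O)/C(C)=C\C)C=O)OC1=O
F16 | step 19 | macrocyclic C3 O-TBS ether (3-silyloxy analogue of 28) | C=C1C(=O)O[C@@H]2C[C@@]3(C)O[C@H]3CC(O[Si](C)(C)C(C)(C)C)C(=C)[C@H](OC(=O)/C(C)=C\C)[C@H](O)[C@@H]12
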